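Ask how much starting material the birch flask still holds at 17 min, and how the starting rate answers to coupling partner and catalyst.

in all of them: starting material 0.800 M

| run | coupling partner | catalyst | target | time |
|---|---|---|---|---|
| ash | 0.640 M | 0.0400 M |  |  |
| alder | 0.960 M | 0.0400 M |  |  |
| maple | 0.640 M | 0.0800 M |  |  |
| oak | 0.640 M | 0.0400 M | 0.400 M |  |
| birch | 0.640 M | 0.0400 M |  | 17 min |

| run | time / min | [starting material] / M |
|---|---|---|
| ash run | 0.27 | 0.7608 |
| ash run | 0.61 | 0.7193 |
| ash run | 1.4 | 0.6406 |
| ash run | 3.0 | 0.5147 |
| ash run | 6.8 | 0.3562 |
| alder run | 0.27 | 0.7475 |
| alder run | 0.61 | 0.6975 |
| alder run | 1.4 | 0.5912 |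
| alder run | 3.0 | 0.4392 |
| alder run | 6.8 | 0.2487 |
| maple run | 0.27 | 0.7287 |
| maple run | 0.61 | 0.6550 |
| maple run | 1.4 | 0.5280 |
| maple run | 3.0 | 0.3819 |
| maple run | 6.8 | 0.2469 |
| oak run | 0.27 | 0.7643 |
| oak run | 0.61 | 0.7222 |
| oak run | 1.4 | 0.6377 |
| oak run | 3.0 | 0.5178 |
| oak run | 6.8 | 0.3558 |

(each reading ± 0.002 M)

- the exponent of [coupling partner] in the starting rate at the charge of the ash run (at the point where two percent of the starting material have become target)
- the exponent of [catalyst] in the starting rate at the charge of the ash run (at the point where two percent of the starting material have become target)
- starting material in the birch run at 17 min, as a share of the starting material charged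

- Overall: starting material + coupling partner -> target, with catalyst as catalyst.
- Constant volume, constant temperature.
- The analysis sees a species whether free or bound.
- An order is taken over about fifteen percent of the charge, up and down.

Start with a crude bracket. The oak readings lie on the ash readings (0.3558 M against 0.3562 M at 6.8 min), so set added target aside and treat birch as the ash run carried further. The two reactants go one for one, so [coupling partner] stays 0.160 M below [starting material]. Coupling partner is thus the limiting reagent, which puts the bound from below at 20.0% of the charge. The last ash reading gives the bound from above, 44.5%.

Now tighten it by hand. From 1.4 min to 3.0 min the ash run reads 0.332 /M/min, and from 3.0 min to 6.8 min it reads 0.368 /M/min. Call this the pair constant: the rate divided by [starting material] times [coupling partner], read as the rise of ln([starting material]/[coupling partner]) per minute, divided by the gap between the two. It climbs as the mean [coupling partner] drops from 0.418 M to 0.275 M.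

Hold the later value over the whole tail, a stingy choice while the climb goes on, and the reckoning puts birch at 28.6%. Then run a straight line through both values to empty coupling partner, which reads 0.440 /M/min. Hold that generous value over the tail, and the reckoning puts birch lower, at 27.4%.

The forecast gives 0.68 for coupling partner, 1 for catalyst and 28.5% for birch, below the upper bound and above the lower. It reads the rate as first order in starting material with saturation in coupling partner, and of the oak run it says that “added target does nothing”.

    catalyst + starting material + coupling partner → target + catalyst (12.54 /M²/min)
    catalyst + coupling partner ⇌ idle catalyst-reagent complex, settled at all times (0.3310 /M)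
    2 coupling partner ⇌ idle reagent dimer, settled at all times (0.7000 /M)

The flask gives 0.67 for coupling partner, 1.0 for catalyst and 27.7% for birch, and that last value lies below the upper bound and above the lower. Over the birch tail the pair constant averages 0.421 /M/min. In the alder run, up to 3.58 min, when the target made is 0.400 M, it averages 0.269 /M/min. Coupling partner bound as idle reagent dimer pulls the order down: with that binding taken away, the apparent order in [coupling partner] goes from 0.67 to 0.85.

The numbers in the tables stem from a simulated flask from invented constants, noise included.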